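We follow the rate.

| setting | alder | cedar | birch | larch |
|---|---|---|---|---|
| electrophile | 5.0 × 10⁻⁴ M | 5.0 × 10⁻⁴ M | 5.0 × 10⁻⁴ M | 5.0 × 10⁻⁴ M |
| nucleophile | 1.10 equiv | 1.10 equiv | 1.10 equiv (fed, over 15 s) | 1.10 equiv |
| free base | 0.800 equiv | 0.800 equiv (fed, over 15 s) | 0.800 equiv | 0.800 equiv (fed, over 15 s) |
| temperature | 60 °C |  | 60 °C | 60 °C |
| time | 25 s | 25 s | 25 s | 25 s |
| remark | everything together at the start | the addition at 40 °C, then warmed to 60 °C; the feed brings no volume worth counting | all else is in the flask from the start; the feed brings no volume worth counting | all else is in the flask from the start; the feed brings no volume worth counting |

    acid set free + free base ⇌ salt of the base (K1 = 6.5 × 10⁵ /M, k1 = 280 /M/s, Ea1 = 48.0 kJ/mol, ΔH1 = 8.00 kJ/mol)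
    nucleophile + acid set free ⇌ protonated nucleophile, settled at all times (K2 = 1.4 × 10⁵ /M, ΔH2 = −46.0 kJ/mol)
    electrophile → decomposition product (k3 = 1.1 × 10⁻⁵ /s, Ea3 = 115 kJ/mol)
    electrophile + target → side product (k4 = 19 /M/s, Ea4 = 44.0 kJ/mol)
    electrophile + nucleophile ⇌ acid set free + target (K5 = 0.67, k5 = 55 /M/s, Ea5 = 58.0 kJ/mol, ΔH5 = −27.0 kJ/mol)
    (constants at 60 °C)

- percentages count the electrophile that a species holds: one side product counts as two
- all constants are for 60 °C and move with temperature by the activation energies and enthalpies

- the flask that comes out highest in share of target in target plus side product, or "all alike" when all lie within 1.5 percentage points (alder / cedar / birch / larch / all alike)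
- share of target in target plus side product at the end, alder
- share of target in target plus side product at the end, cedar
- share of target in target plus side product at the end, birch
- share of target in target plus side product at the end, larch

In alder the target step starts at 0.0303 /s per electrophile, which held for 25 s would lower the natural logarithm of c electrophile by 0.758. That pace follows the free nucleophile, and each target costs two of it, one in the target step and one to the acid set free. The reason is that protonation holds that acid on the nucleophile, 77 held per acid free at the start. The free base reaches only the free part, which at the start stretches the forward half-life of the acid in step 1 from 6.2 s to 477 s, far beyond the run. So we drop the free base from the reckoning, for alder, cedar and larch.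

In logarithms the slowing is then a straight line in this reckoning: the logarithm of c nucleophile over c electrophile falls steadily at 0.0247 /s. For the end of alder we reckon that ratio at 0.539 of its start. The nucleophile factor, free nucleophile over its charge, then comes to 0.344, the electrophile factor, electrophile over its charge, to 0.638, and together they put the forward target step at 0.220 of its starting rate.

The side step over the target step goes as k4 c target over k5 c nucleophile, so electrophile cancels. Summing this, with two electrophiles held per side product, gives the constants' ratio 0.345, the inverse of the selectivity factor, times a bracket: the logarithm of one over the nucleophile factor, divided by one minus that factor, less one. For alder this is 0.216, the side ratio, the electrophile held in side product per electrophile held in target. The share is then 82.2% for alder and 82.2% for larch.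

Cedar's 15 s at 40 °C run the target step at 0.263 of its pace, so we count cedar as 13.9 s at 60 °C. We reckon its ratio at 0.708, its nucleophile factor at 0.522, and its side ratio at 0.124, below alder's, which gives 88.9%. Birch starts without nucleophile, so this reckoning gives it no figure, and among the flasks reckoned we pick cedar.

The forecast gave 83% for alder, 88% for cedar, 85% for birch and 83.2% for larch, and named cedar, with cedar “leaving less target built up alongside electrophile”. Its alder figure lies above ours and its cedar figure below.

The simulation gives 82.0% for alder, 88.4% for cedar, 85.6% for birch and 82.0% for larch, with cedar highest, so the forecast held.

In larch the simulated side product over target at the end is 0.220 against our reckoned side ratio 0.216, with 98.3% of the free base still standing. The neighbour of larch with 4.40 equiv of nucleophile takes the same reckoning: we put its ratio at 5.21 of its start, its nucleophile factor at 0.598, and its side ratio at 0.0965, a share of 91.2%. The simulation reads 91.3% for that neighbour, with 9.91% of the electrophile left.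

Its constants are assumed; the flask was simulated.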